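**Numbering used throughout.** Ring A is the cyclohexadienone: C1 ring ketone, C2 (hexanoyl), C3 (enol C–OH), C4 (quaternary: methyl, prenyl), C5 (enol C–OH), C6 (carries the bridging CH2). Ring B is the aromatic ring, with primed atoms and C1' on the bridge.

## The problem

- The target is a methylene-bridged pair of acylphloroglucinols: aromatic ring B (3-butanoyl-2,4-dihydroxy-6-methoxyphenyl) and dearomatised ring A (an enolised 2-acyl-4,4-dialkylcyclohexane-1,3,5-trione), joined by one CH2 between C6 and C1'.
- The only stereocentre is the quaternary carbon C4 of ring A, and it is R.
- C4 lies between two locally identical carbonyl-level carbons, C3 and C5. It is stereogenic only because C2 carries the hexanoyl group and C6 the arylmethyl group. No neighbouring stereocentre can relay its configuration, so it must be set absolutely, by an operation that tells apart two arms that differ two bonds away.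
- The usual entry, C-alkylation of a flat phloroglucinol anion, creates C4 on the finished ring, where this difference is remote. It must also beat O-alkylation and alkylation at the unsubstituted ring carbon.
- The feature that makes the key step possible: C3–C4–C5 of ring A is a 2,2-disubstituted malonyl unit, and C6–C1–C2 with the exocyclic hexanoyl carbonyl is nonane-2,4-dione. Ring A is therefore a tetraketide that can be closed by two C-acylations (C5–C6 and C2–C3). The configuration of C4 is then decided only by which malonyl carbonyl becomes C3 and which becomes C5.
- Once quaternary, C4 cannot epimerise, and enol tautomerism does not touch it.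
- The rest is fragile: protic acid cyclises the prenyl alkene onto a neighbouring oxygen, hot alkali removes the exocyclic acyl group by retro-Claisen cleavage, and strong base exchanges the methylene bridge between the halves of such dimers.
- Ring B is symmetric before bridging (two equivalent free positions), so it can react twice.

## Retrosynthesis

**Bridge (16 to 9 and 14).** The bond between the bridging CH2 and C6 of ring A is cut. The nucleophile is the chiral trione 9, which has a single nucleophilic carbon (C6). The electrophile is the ortho-quinone methide 15, released from the Mannich base 14 of ring B. The neighbouring cut (CH2–C1', with ring A as electrophile) or free formaldehyde with both halves would give statistical homo-dimers and would put the costly chiral half at risk of self-condensation. With 14, the one-carbon unit is already fixed on the cheap symmetric half, and 9 cannot react twice. The forward reaction must run close to neutral, without strong base.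

**Ring A (9 to 6 and 7, through 8).** Two ring bonds are cut, C5–C6 and C2–C3. This gives the malonyl unit 6 (C3–C4–C5 with methyl and prenyl) and nonane-2,4-dione 7 (C6, C1, C2 and the hexanoyl chain). Against the cut at C4–CH2 (dearomative prenylation), this one needs no stereocontrol on the ring. The configuration of C4 becomes a question of chemoselectivity between two different carboxyl derivatives in 6. The hexanoyl group and the free C6–H are placed by the construction itself. The precursors are a C10 malonate and a commercial diketone. The forward reaction must acylate the terminal carbon of the dianion of 7 at the imidazolide carbonyl only, then close the ring by Claisen condensation onto the ester.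

**Differentiated malonate (6 to 5 to 4).** The imidazolide 6 comes from half-ester 5, and 5 from the mixed diester 4 by removal of the tert-butyl group alone. The tert-butyl/methyl pair is chosen because one ester can be removed without hydrolysis, and the remaining methyl ester is a competent Claisen acceptor. The forward steps must spare the prenyl alkene, so no protic acid is used.

**Stereocentre (4 to 2 and 3).** The C4–CH2 (prenyl) bond is cut on the open-chain malonate. At this stage the two carbonyl arms are directly attached to the prochiral carbon and differ strongly (OMe against OtBu). A chiral ammonium counter-ion can therefore distinguish the enolate faces. The same bond in the ring is flanked by two nearly identical enols. Precursor 2 is one step from tert-butyl propanoate 1, and 3 is prenyl bromide.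

**Ring B (14 to 13 to 12 to 10 and 11).** The aminomethyl group of 14 is removed to give the symmetric ketone 13. This comes from triol 12 by methylation of the one non-chelated hydroxyl, and 12 from phloroglucinol 10 and butanoyl chloride 11. Symmetry means that no regiochemical question arises until the bridge is made.

## Roads not taken

**Alternative 1:** the obvious cut is the C4–CH2 (prenyl) bond on the intact ring.
- Forward key step: the aromatic ketone A1 (1-(2,4,6-trihydroxy-3-methylphenyl)hexan-1-one) is C-prenylated with 3 and base at the methyl-bearing carbon. This dearomative alkylation of an ambident phenoxide gives the dienone A2, which is bridged to ring B as in step 9.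
- Why the chosen plan is better: this route is short, but it gives racemic A2. C4 is created on a flat ring, and O-alkylation and prenylation at the unsubstituted ring carbon compete. An enantioselective version would need a catalyst-bound prenyl electrophile that stays linear and also distinguishes the ring faces, for which no close precedent is apparent. The single enantiomer would therefore come from resolution of A2, discarding half of an advanced intermediate. The chosen plan sets C4 on a small malonate and rebuilds the ring with full regiocontrol.

**Alternative 2:** cut the bridge and the hexanoyl group from an achiral ring.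
- Forward key step: the prochiral trione A3 (3,5-dihydroxy-4-methyl-4-prenylcyclohexa-2,5-dien-1-one) would add, under a chiral catalyst, through one of its two enantiotopic carbons to ortho-quinone methide 15. This would give A4, and C-acylation at the remaining ring carbon would give 16.
- Why the chosen plan is better: the enantiotopic carbons are two bonds from C4, and the product configuration depends only on which one reacts. The catalyst would have to read the methyl/prenyl difference across the planar dienolate, which no known reaction type does reliably. Double alkylation gives achiral by-products, and the late C-acylation would have to avoid the phenols of ring B. The chosen plan makes the same distinction where the groups are adjacent and chemically different.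

**Alternative 3:** close ring A last, with both halves already joined.
- Forward key step: imidazolide 6 would acylate the dianion of the ring-B-bearing diketone A5 (1-[3-butanoyl-6-methoxy-2,4-bis(methoxymethoxy)phenyl]decane-3,5-dione). Claisen closure would give the protected dimer A6, and deprotection would give 16.
- Why the chosen plan is better: both termini of A5 are methylene groups, so the site of the second deprotonation is not controlled; 7 offers a methyl against a methylene. A5 needs its own multi-step synthesis with phenol protection, and its butanoyl ketone is a further enolisable site. Unmasking A6 needs acid, which threatens the prenyl group. Bridging last under neutral conditions avoids all three problems.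

Key step: step 5

**Assumptions.**
- Enolised polycarbonyl compounds are drawn and named as the tautomer of the given SMILES; they will exist as equilibrating enol forms, which does not affect C4.
- The cinchoninium catalyst of step 2 is assumed to give (S)-4. If it gives the antipode, the pseudoenantiomeric N-(9-anthracenylmethyl)cinchonidinium chloride is used and nothing else changes.

## Steps

Step 1
Reactants: 1 tert-butyl propanoate
Product: 2 1-tert-butyl 3-methyl 2-methylpropanedioate (racemic, configurationally labile)
Conditions: LiN(iPr)2 (2.1 equiv), THF, −78 °C; ClCO2Me, −78 → 0 °C; 1 M HCl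
Reagents that add atoms: methyl chloroformate, COC(Cl)=O
Why: C-acylation of a lithium ester enolate with a chloroformate (crossed Claisen-type acylation); the second equivalent of base deprotonates the more acidic malonate as it forms, so the product is strictly mono-methylated at C2.

Step 2
Reactants: 2 1-tert-butyl 3-methyl 2-methylpropanedioate; 3 1-bromo-3-methylbut-2-ene (prenyl bromide)
Product: 4 1-tert-butyl 3-methyl (2S)-2-methyl-2-(3-methylbut-2-en-1-yl)propanedioate
Conditions: N-(9-anthracenylmethyl)cinchoninium chloride (10 mol %), 50% aq KOH, toluene, −20 °C
Reagents that add atoms: none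
Why: Enantioselective phase-transfer α-alkylation of an α-methylmalonate tert-butyl/methyl diester with an allylic bromide, a known reaction type for this ester pair. The chiral ammonium cation pairs with the enolate, and the size difference between OtBu and OMe exposes one enantioface to SN2 attack at the primary carbon of 3 (linear prenyl, no SN2′); this sets the quaternary stereocentre, which has no α-hydrogen and is fixed from here on.

Step 3
Reactants: 4 1-tert-butyl 3-methyl (2S)-2-methyl-2-(3-methylbut-2-en-1-yl)propanedioate
Product: 5 (2R)-3-methoxy-2-methyl-2-(3-methylbut-2-en-1-yl)-3-oxopropanoic acid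
Conditions: Me3SiOSO2CF3, 2,6-lutidine, CH2Cl2, 0 °C → rt; then aqueous citric acid
Reagents that add atoms: none
Why: Silyl-triflate-mediated cleavage of a tert-butyl ester: O-silylation, loss of the tert-butyl cation as 2-methylpropene to the hindered base, hydrolysis of the silyl ester on work-up. The methyl ester cannot ionise, and the buffered aprotic medium avoids the protic acid that would lactonise the acid onto the prenyl alkene; the descriptor changes from S to R only because the priorities of the two arms change. Since 5 is an acid, its optical purity can be raised here by crystallisation of an amine salt.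

Step 4
Reactants: 5 (2R)-3-methoxy-2-methyl-2-(3-methylbut-2-en-1-yl)-3-oxopropanoic acid
Product: 6 methyl (2R)-3-(1H-imidazol-1-yl)-2-methyl-2-(3-methylbut-2-en-1-yl)-3-oxopropanoate
Conditions: 1,1'-carbonyldiimidazole, THF, rt; concentrated and used crude
Reagents that add atoms: 1,1'-carbonyldiimidazole, O=C(n1ccnc1)n1ccnc1
Why: Activation of the acid as its acyl imidazolide under neutral conditions; the quaternary α-carbon excludes ketene formation and racemisation, the methyl ester is inert, and the two malonate carbonyls now differ strongly in electrophilicity.

Step 5
Reactants: 6 methyl (2R)-3-(1H-imidazol-1-yl)-2-methyl-2-(3-methylbut-2-en-1-yl)-3-oxopropanoate; 7 nonane-2,4-dione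
Product: 9 (4R)-2-hexanoyl-3,5-dihydroxy-4-methyl-4-(3-methylbut-2-en-1-yl)cyclohexa-2,5-dien-1-one, via triketo ester 8 (not isolated)
Conditions: 7 (3 equiv), LiN(iPr)2 (6 equiv), THF, −78 → 0 °C; 6 in THF, −78 → 0 °C; then NaOMe, MeOH, 0 → 40 °C; cold 1 M HCl to pH 3
Reagents that add atoms: none
Why: The dilithio dianion of 7, formed at the central carbon and then at the methyl group (the usual site of second deprotonation of a methyl alkyl β-diketone), attacks with its terminal carbon the imidazolide carbonyl of 6, the most electrophilic carbonyl present, to give the 3,5,7-triketo ester 8 as its polyanion; three equivalents of dianion absorb the imidazole N–H and the new acidic methylene. Methoxide in methanol then equilibrates the enolates, and the doubly stabilised chain carbon between the 5- and 7-carbonyls of 8 adds to the methyl ester and expels methoxide, a 6-exo-trig Claisen (Dieckmann-type) closure that forms the C2–C3 bond of ring A. The closest known reaction types are the terminal acylation of β-diketone dianions to 1,3,5-triketones and the Claisen cyclisation of 3,5,7-trioxoalkanoates to acylphloroglucinols. No stereocentre is created: C4 comes from 6, has no α-hydrogen and cannot epimerise, and its configuration in 9 is fixed by which carbonyl of 6 is attacked first, so that the imidazolide carbon becomes C5 (next to the free C6–H) and the ester carbon becomes C3 (next to the hexanoyl-bearing C2). The selectivities needed are imidazolide over ester in the first acylation (leaving-group difference, low temperature, and complete consumption of 6 before methoxide is added), methyl over methylene in the dianion, and C- over O-cyclisation in the closure. The aldol mode that competes in ordinary tetraketides is excluded because C4 is quaternary, an enol lactone formed by O-attack is reopened by methoxide, and only the C-cyclised product leaves the equilibrium as its stable vinylogous-acid anion. The geminal substituents at C4 favour closure, and the enolates protect the 3-ketone of 8 and both ring ketones of 9 against retro-Claisen cleavage.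

Step 6
Reactants: 10 benzene-1,3,5-triol (phloroglucinol); 11 butanoyl chloride
Product: 12 1-(2,4,6-trihydroxyphenyl)butan-1-one
Conditions: AlCl3 (3 equiv), CH2Cl2/MeNO2, 0 °C → 40 °C; ice/aq HCl
Reagents that add atoms: none
Why: Friedel–Crafts C-acylation of phloroglucinol; the three ring positions are equivalent and the acyl group deactivates the ring against a second acylation.

Step 7
Reactants: 12 1-(2,4,6-trihydroxyphenyl)butan-1-one
Product: 13 1-(2,6-dihydroxy-4-methoxyphenyl)butan-1-one
Conditions: (MeO)2SO2 (1.0 equiv), K2CO3 (1.0 equiv), acetone, rt → reflux
Reagents that add atoms: dimethyl sulfate, COS(=O)(=O)OC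
Why: Selective O-methylation of the 4-hydroxyl, the most acidic phenol (para to the carbonyl) and the only one not hydrogen-bonded to the ketone; one equivalent of reagent leaves the two chelated ortho-hydroxyls free.

Step 8
Reactants: 13 1-(2,6-dihydroxy-4-methoxyphenyl)butan-1-one
Product: 14 1-{3-[(dimethylamino)methyl]-2,6-dihydroxy-4-methoxyphenyl}butan-1-one
Conditions: 40% aq Me2NH (1.0 equiv), 37% aq CH2O (1.0 equiv), EtOH, 0 °C → rt
Reagents that add atoms: formaldehyde, C=O; dimethylamine, CNC
Why: Phenolic Mannich reaction at one of the two equivalent free positions of the electron-rich ring; one equivalent of iminium ion limits the reaction to mono-aminomethylation and leaves the second position as the ring hydrogen of the target.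

Step 9
Reactants: 9 (4R)-2-hexanoyl-3,5-dihydroxy-4-methyl-4-(3-methylbut-2-en-1-yl)cyclohexa-2,5-dien-1-one; 14 1-{3-[(dimethylamino)methyl]-2,6-dihydroxy-4-methoxyphenyl}butan-1-one
Product: 16 (4R)-6-[(3-butanoyl-2,4-dihydroxy-6-methoxyphenyl)methyl]-2-hexanoyl-3,5-dihydroxy-4-methyl-4-(3-methylbut-2-en-1-yl)cyclohexa-2,5-dien-1-one (CNP0219674.1), via ortho-quinone methide 15 (not isolated)
Conditions: 14 (1.3 equiv), 1,4-dioxane, 80 °C, argon purge
Reagents that add atoms: none
Why: Mannich-base route to an ortho-quinone methide with Michael capture by a cyclic 1,3-dicarbonyl carbon acid: the vinylogous acid 9 protonates the benzylic amine of 14, dimethylamine is expelled with the push of the ortho-hydroxyl to give 15, and the enolate of 9 adds through C6, its only nucleophilic carbon, after which tautomerisation restores ring B. The medium stays close to neutral, which spares the prenyl and hexanoyl groups and avoids base-induced exchange of the bridge; C4 is not involved.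

## Compound list

1 | tert-butyl propanoate | CCC(=O)OC(C)(C)C | starting material
2 | 1-tert-butyl 3-methyl 2-methylpropanedioate (racemic) | COC(=O)C(C)C(=O)OC(C)(C)C | intermediate
3 | 1-bromo-3-methylbut-2-ene (prenyl bromide) | CC(C)=CCBr | starting material
4 | 1-tert-butyl 3-methyl (2S)-2-methyl-2-(3-methylbut-2-en-1-yl)propanedioate | COC(=O)[C@](C)(CC=C(C)C)C(=O)OC(C)(C)C | intermediate
5 | (2R)-3-methoxy-2-methyl-2-(3-methylbut-2-en-1-yl)-3-oxopropanoic acid | COC(=O)[C@](C)(CC=C(C)C)C(O)=O | intermediate
6 | methyl (2R)-3-(1H-imidazol-1-yl)-2-methyl-2-(3-methylbut-2-en-1-yl)-3-oxopropanoate | COC(=O)[C@](C)(CC=C(C)C)C(=O)n1ccnc1 | intermediate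
7 | nonane-2,4-dione | CCCCCC(=O)CC(C)=O | starting material
8 | methyl (2R)-2-methyl-2-(3-methylbut-2-en-1-yl)-3,5,7-trioxododecanoate | COC(=O)[C@](C)(CC=C(C)C)C(=O)CC(=O)CC(=O)CCCCC | intermediate (not isolated)
9 | (4R)-2-hexanoyl-3,5-dihydroxy-4-methyl-4-(3-methylbut-2-en-1-yl)cyclohexa-2,5-dien-1-one | CCCCCC(=O)C1=C(O)[C@](C)(CC=C(C)C)C(O)=CC1=O | intermediate
10 | benzene-1,3,5-triol (phloroglucinol) | Oc1cc(O)cc(O)c1 | starting material
11 | butanoyl chloride | CCCC(Cl)=O | starting material
12 | 1-(2,4,6-trihydroxyphenyl)butan-1-one | CCCC(=O)c1c(O)cc(O)cc1O | intermediate
13 | 1-(2,6-dihydroxy-4-methoxyphenyl)butan-1-one | CCCC(=O)c1c(O)cc(OC)cc1O | intermediate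
14 | 1-{3-[(dimethylamino)methyl]-2,6-dihydroxy-4-methoxyphenyl}butan-1-one | CCCC(=O)c1c(O)cc(OC)c(CN(C)C)c1O | intermediate
15 | 2-butanoyl-3-hydroxy-5-methoxy-6-methylidenecyclohexa-2,4-dien-1-one | CCCC(=O)C1=C(O)C=C(OC)C(=C)C1=O | intermediate (not isolated)
16 | (4R)-6-[(3-butanoyl-2,4-dihydroxy-6-methoxyphenyl)methyl]-2-hexanoyl-3,5-dihydroxy-4-methyl-4-(3-methylbut-2-en-1-yl)cyclohexa-2,5-dien-1-one | CCCCCC(=O)C1=C(O)[C@](C)(CC=C(C)C)C(O)=C(Cc2c(OC)cc(O)c(C(=O)CCC)c2O)C1=O | target

## Step count and risks

Total: 9 steps. Longest linear sequence: 6 steps (1, 2, 3, 4, 5, 9); ring B takes 3 steps (6, 7, 8) before the union.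

**Step 5 (key step).**
- What may go wrong: the stabilised carbanion may close slowly onto the hindered, neopentyl-type ester, so that O-cyclisation to an enol lactone or cleavage of the chain takes over. Partial deprotonation of 7 at its methylene terminus would give a regioisomeric ring.
- Fallback (sets out from 5 and 7, returns at 9 through isolated 8): the two bond formations are separated and the first is made with a neutral nucleophile.
  - Acid 5 is converted with 1-chloro-N,N,2-trimethylprop-1-en-1-amine in CH2Cl2 into the acid chloride, methyl (2S)-3-chloro-2-methyl-2-(3-methylbut-2-en-1-yl)-3-oxopropanoate F1.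
  - Diketone 7 is converted by two successive silylations into the bis(silyl enol ether), (3Z)-2,4-bis(trimethylsilyloxy)nona-1,3-diene F2.
  - Mukaiyama-type acylation of the terminal carbon of F2 by F1 (CH2Cl2, −78 °C → rt) gives 8 after aqueous work-up.
  - Isolated 8 is cyclised on its own with KOtBu in THF to 9.

**Step 2.**
- What may go wrong: facial discrimination on an acyclic enolate with a small OMe group may be insufficient, the sense of induction may be unexpected, or the methyl ester may be partly saponified in the basic aqueous phase.
- Fallback (sets out from 3, returns at 5, making step 3 unnecessary): the stereocentre is set by enzymatic desymmetrisation instead of asymmetric alkylation.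
  - Dimethyl 2-methylpropanedioate F3 is alkylated with 3 (NaH, THF) to the achiral diester, dimethyl 2-methyl-2-(3-methylbut-2-en-1-yl)propanedioate F4.
  - Pig liver esterase in pH 7.5 phosphate buffer hydrolyses one of its two enantiotopic ester groups to 5.
  - Optical purity is raised by crystallisation of a salt with enantiopure 1-phenylethylamine.
  - The unwanted antipode is returned to F4 by methylation (MeI, K2CO3), so the wrong enantiomer is recycled through an achiral compound.

**Step 9.**
- What may go wrong: the ortho-quinone methide may condense with its own precursor faster than it is captured by the weakly nucleophilic anion of 9, ring B may be alkylated twice, and the liberated amine may exchange the methylene bridge between the halves.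
- Fallback (sets out from 13 and 9, returns at 16): the bridge carbon is brought in at the aldehyde oxidation level and the bond is made irreversibly by reduction.
  - Vilsmeier–Haack formylation of 13 (POCl3, DMF; aqueous NaOAc) gives 3-butanoyl-2,4-dihydroxy-6-methoxybenzaldehyde F5.
  - Reductive Knoevenagel alkylation of 9 with F5 (L-proline catalyst, diethyl 2,6-dimethyl-1,4-dihydropyridine-3,5-dicarboxylate as Hantzsch ester, CH2Cl2, rt) proceeds through the alkylidene trione, (6S)-2-[(3-butanoyl-2,4-dihydroxy-6-methoxyphenyl)methylidene]-4-hexanoyl-5-hydroxy-6-methyl-6-(3-methylbut-2-en-1-yl)cyclohex-4-ene-1,3-dione F6 (not isolated; alkene geometry immaterial; configuration at the quaternary carbon as in 9).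
  - Conjugate reduction of F6 in the same flask gives 16.

**Step 7.**
- What may go wrong: methylation may go on to the dimethyl ether or give a mixture of mono-ethers, which lowers the supply of 13.
- Fallback (sets out from 11, returns at 13): the pattern is reached by subtraction instead of addition.
  - Friedel–Crafts acylation of 1,3,5-trimethoxybenzene F7 with 11 (AlCl3, CH2Cl2, 0 °C) gives 1-(2,4,6-trimethoxyphenyl)butan-1-one F8.
  - Chelation-directed cleavage of the two methoxy groups ortho to the ketone (excess AlCl3, chlorobenzene, 80 °C) leaves the para-methoxy group and gives 13.

## Further compounds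

F1 | step 5 | methyl (2S)-3-chloro-2-methyl-2-(3-methylbut-2-en-1-yl)-3-oxopropanoate | COC(=O)[C@](C)(CC=C(C)C)C(Cl)=O
F2 | step 5 | (3Z)-2,4-bis(trimethylsilyloxy)nona-1,3-diene | C=C(O[Si](C)(C)C)/C=C(\O[Si](C)(C)C)CCCCC
F3 | step 2 | dimethyl 2-methylpropanedioate | COC(=O)C(C)C(=O)OC
F4 | step 2 | dimethyl 2-methyl-2-(3-methylbut-2-en-1-yl)propanedioate | COC(=O)C(C)(CC=C(C)C)C(=O)OC
F5 | step 9 | 3-butanoyl-2,4-dihydroxy-6-methoxybenzaldehyde | CCCC(=O)c1c(O)cc(OC)c(C=O)c1O
F6 | step 9 | (6S)-2-[(3-butanoyl-2,4-dihydroxy-6-methoxyphenyl)methylidene]-4-hexanoyl-5-hydroxy-6-methyl-6-(3-methylbut-2-en-1-yl)cyclohex-4-ene-1,3-dione | CCCCCC(=O)C1=C(O)[C@](C)(CC=C(C)C)C(=O)C(=Cc2c(OC)cc(O)c(C(=O)CCC)c2O)C1=O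
F7 | step 7 | 1,3,5-trimethoxybenzene | COc1cc(OC)cc(OC)c1
F8 | step 7 | 1-(2,4,6-trimethoxyphenyl)butan-1-one | CCCC(=O)c1c(OC)cc(OC)cc1OC
A1 | alternative 1 | 1-(2,4,6-trihydroxy-3-methylphenyl)hexan-1-one | CCCCCC(=O)c1c(O)cc(O)c(C)c1O
A2 | alternative 1 | racemic 2-hexanoyl-3,5-dihydroxy-4-methyl-4-(3-methylbut-2-en-1-yl)cyclohexa-2,5-dien-1-one | CCCCCC(=O)C1=C(O)C(C)(CC=C(C)C)C(O)=CC1=O
A3 | alternative 2 | 3,5-dihydroxy-4-methyl-4-(3-methylbut-2-en-1-yl)cyclohexa-2,5-dien-1-one (achiral) | CC(C)=CCC1(C)C(O)=CC(=O)C=C1O
A4 | alternative 2 | (4S)-2-[(3-butanoyl-2,4-dihydroxy-6-methoxyphenyl)methyl]-3,5-dihydroxy-4-methyl-4-(3-methylbut-2-en-1-yl)cyclohexa-2,5-dien-1-one | C1=C(O)[C@](C)(CC=C(C)C)C(O)=C(Cc2c(OC)cc(O)c(C(=O)CCC)c2O)C1=O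
A5 | alternative 3 | 1-[3-butanoyl-6-methoxy-2,4-bis(methoxymethoxy)phenyl]decane-3,5-dione | CCCCCC(=O)CC(=O)CCc1c(OC)cc(OCOC)c(C(=O)CCC)c1OCOC
A6 | alternative 3 | (4R)-6-{[3-butanoyl-6-methoxy-2,4-bis(methoxymethoxy)phenyl]methyl}-2-hexanoyl-3,5-dihydroxy-4-methyl-4-(3-methylbut-2-en-1-yl)cyclohexa-2,5-dien-1-one | CCCCCC(=O)C1=C(O)[C@](C)(CC=C(C)C)C(O)=C(Cc2c(OC)cc(OCOC)c(C(=O)CCC)c2OCOC)C1=O
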